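Read the early points of the eta run, which is the very flask asked about, followed so far: target climbs to 25.1% by 6.00 min, then flattens at 56.0% by 50.0 min and 55.1% by 80.0 min.

- eta: starting material 26 mM; second substrate 13 mM; coupling partner 46.8 mM; free catalyst 1.3 mM; the very flask that is asked about, followed so far
- flask: starting material 26 mM; second substrate 13.0 mM; coupling partner 46.8 mM; free catalyst 1.3 mM; time 1.5 h

- eta (time / min: target / %): 6.00: 25.1; 20.0: 48.8; 30.0: 53.8; 50.0: 56.0; 80.0: 55.1

(readings scatter by 1 percentage point)

- additions leave the volume as it is
- a reading or a percentage of target counts all its forms, free or not

- alder: change nothing and wait 3.0 h more
- maple: at 1.5 h add starting material, 50.0% of the amount charged, then wait 3.0 h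
- birch: at 1.5 h add free catalyst, 100% of the amount charged, then wait 3.0 h
- cedar: at 1.5 h add coupling partner, 100% of the amount charged, then wait 3.0 h

* target, in percent of the starting material first charged, at 1.5 h
* the option that brings most further target ("none" if no option brings more than 2 percentage points) (alder / maple / birch / cedar / none)
* target present, in percent of the starting material first charged, after alder
* target present, in percent of the starting material first charged, after cedar

Build this flask one process at a time. Take the main step first, starting material with coupling partner, one for one: the partner charge of 46.8 mM stands above the 26 mM of starting material, so this step alone promises 100 percent target. The readings stop at 56.0%, lower than that, so add the way back. Suppose dissolved target has a ceiling and the excess stands as solid, which the note on forms "free or not" permits. The forward rate then goes with free starting material times free coupling partner, while the back rate stays fixed as long as solid stands. Divide one by the other and time drops out: at the stall the ratio is one, so that product holds one value, which is thermodynamic control.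

To fill in the value, add the last process. Suppose second substrate also consumes coupling partner one for one, with half of its charge used by 50.0 min. Starting material left is then 11.4 mM and partner left 25.7 mM. Call their product, 2.94 × 10⁻⁴ M^2, the standing product.

Now use it. Let second substrate run through its charge and solve the balance again: my reckoning puts target at 47.3% after alder, down from the 55.1% read at 80.0 min, which I also take as my figure for 1.5 h. Free catalyst stands nowhere in the product, so I reckon birch at about the alder figure. Maple gives 73.2%, and cedar gives 81.0%, more than maple. So my pick is cedar.

The forecast reads 55.5% now, 55.5% after alder and 56% after cedar, and it picks birch, naming as the most likely cause that “the catalyst dies or gets sequestered”. My reckoning differs from it on the pick and on both later figures.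

The flask gives 54.5% now, 50.3% after alder and 82.4% after cedar, and the best option is cedar, with birch at −4.9 percentage points against cedar at 28 points.

crystals ⇌ target, rate k1*(cs1 - [target]) while solid is left; crystals form when [target] > cs1 (solubility = 1.80 mM, k = 0.0240 s⁻¹); coupling partner + catalyst intermediate A ⇌ free catalyst + target (K = 0.400, k = 7.70 M⁻¹ s⁻¹); starting material + free catalyst ⇌ catalyst intermediate A (K = 17.0 M⁻¹, k = 1.90 M⁻¹ s⁻¹); second substrate + free catalyst ⇌ catalyst intermediate B (K = 29.0 M⁻¹, k = 1.50 M⁻¹ s⁻¹); coupling partner + catalyst intermediate B → free catalyst + second product (k = 0.520 M⁻¹ s⁻¹) At 90.0 min this flask holds crystals at 47.6%, and its standing product reads 2.58 × 10⁻⁴ M^2. Carry that to the neighbour charged with 120 mM of coupling partner, taking its second substrate as used: the balance gives 88.2% target. At 90.0 min that neighbour, with second substrate down to 1.12% of its charge, stands at 87.7%.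

The readings stem from a simulated flask on assumed constants, and the scatter is random.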